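## The problem

Target 17, 1-(7-hydroxy-5-methoxy-2,2-dimethyl-2H-chromen-6-yl)-2-(4-methoxyphenyl)ethanone, is an achiral acylphloroglucinol whose benzene ring (ring A) is fused to a 2,2-dimethyl-2H-pyran (ring B) through O1/C8a and C4a/C4 and carries a methoxy group at C5, a 4-methoxyphenylacetyl group at C6 and a free hydroxyl at C7. There is no stereocentre, so the difficulty is purely regiochemical: the three oxygens of a phloroglucinol core must end as three different functions, the ring ether O1, the methyl ether at C5 and the hydrogen-bonded phenol at C7. Ring B must be fused at the carbon next to the methoxy-bearing C5, not at C8 next to the phenol. The ketone carbon sits on C6 between two oxygenated carbons, so the C6–C(=O) bond is crowded, and the CH2 between ketone and anisyl ring is doubly activated and open to C-alkylation under strong base. The C3=C4 double bond of ring B, a styrene conjugated to a very electron-rich arene, will not survive strong acid, electrophilic oxidants or hydrogenation. The anisyl methyl ether rules out global Lewis-acid ether cleavage, so phenols have to be masked as acetals that leave under mild acid. The key step is possible because the ketone carbon is bonded only to aromatic C6 and to the benzylic CH2, so it can enter as carbon monoxide. C6 also corresponds to one of three equivalent CH positions of a threefold-symmetric phloroglucinol triether, so the aryl halide is reached without any regiochemical choice.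

## Retrosynthesis

**17 back to 15.** No skeletal bond is cut. The C7 hydroxyl and the C5 methoxy group differ only by a methyl group, so the phenol of 17 is traced to the MOM ether 16, and the C5 methyl ether of 16 to the free phenol 15. The MOM group is a placeholder for hydrogen: it lets the ring be closed toward a free, chelated hydroxyl, which is then methylated. The forward steps must methylate a hindered, hydrogen-bonded phenol without touching the benzylic CH2, and must cleave an acetal without harming the chromene.

**15 back to 12.** Ring B is opened at C4a–C4. Chromene 15 comes from the aryl 1,1-dimethylpropargyl ether 12 by aromatic Claisen rearrangement, hydrogen shift and oxa-6π closure, through 13 and 14. The neighbouring cut, condensation of a free phenol with an unsaturated aldehyde, would leave open which of two oxygens becomes O1. In 12 that oxygen is fixed before heating, and only the choice between the two ortho carbons remains. The forward reaction must go to the carbon flanked by the chelated hydroxyl; the hydrogen bond to the ketone is the control element.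

**12 back to 9 and 10.** Two O–C bonds are cut. The MOM ether of 12 comes from the symmetric diol 11, where either ortho hydroxyl gives the same product and the second is held back by chelation. Ether 11 comes from triol 9 and 3-chloro-3-methylbut-1-yne 10. The alkylation must distinguish the hydroxyl para to the ketone from the two ortho hydroxyls, which its higher acidity and freedom from chelation should allow.

**9 back to 8.** The three acetal O–CH2 bonds are cut. No reagent exposes the para oxygen of 8 alone, so all three MOM groups are removed and the acidity gradient of 9 is used instead.

**8 back to 4, 6 and 7 (key disconnection).** Both bonds of the ketone carbon are cut, C6–C(=O) and C(=O)–CH2, leading to aryl iodide 4, (4-methoxybenzyl)zinc chloride 6 and carbon monoxide 7. The nearest neighbours cut only the C6–C(=O) bond. Electrophilic acylation of 1 with an arylacetic acid derivative is the shortest known way to 9 for this target and is kept as the fallback. Acylation of aryllithium 3 would pit a hindered, basic nucleophile against an enolisable arylacetyl electrophile. The carbonylative cut has three points in its favour: the small CO molecule forms the crowded bond, the conditions are neutral toward acetals, and the assembly is modular, so that the benzyl partner can be varied or the carbonyl carbon isotopically labelled. The precursors are one symmetric arene and one benzylic halide. The forward reaction must insert CO before the benzyl group is transferred.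

**4 back to 1, and 6 back to 5.** Iodide 4 is traced through aryllithium 3 to triether 2 and phloroglucinol 1. All three ring hydrogens of 2 are equivalent and each lies between two directing acetal oxygens. Zinc reagent 6 comes from 4-methoxybenzyl chloride 5 by direct metal insertion.

## Roads not taken

**Alternative 1:** The cut opens ring B completely (O1–C8a, C4a–C4 and O1–C2). It leads to 3-methoxy-5-(methoxymethoxy)benzyne A3, released by CsF from silyl triflate A2, and to 3-methylbut-2-enal A4. In the forward step the oxygen of aldehyde A4 adds to the carbon of aryne A3 remote from the methoxy group and the aryl anion closes onto the carbonyl carbon. The resulting benzoxete opens to an ortho-quinone methide, which closes by oxa-6π electrocyclisation to 5-methoxy-7-(methoxymethoxy)-2,2-dimethyl-2H-chromene A1.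
- Merits: ring B is made in one operation, and the polarisation of aryne A3, not a Claisen preference, places the methoxy group next to C4a. No placeholder exchange is needed.
- Weak points: A2 is a benzene with four different substituents in fixed order, reachable from 1 only through statistical mono-protections and an ortho-silylation sequence. The aryne–aldehyde addition competes with capture of the intermediates by a second aryne or aldehyde. The ketone is still missing: A1 has two open positions, C6 between two oxygens and C8 between an oxygen and O1, and the enolisable side chain must then be attached selectively at C6.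
- Comparison: this road fixes the ring-fusion regiochemistry better and would save the three placeholder steps. The chosen plan sets against it a symmetric, one-step precursor, a ketone construction with no regiochemical question, and catalytic steps of an established type.

**Alternative 2:** The cut goes through ring A itself. Methyl 8-(4-methoxyphenyl)-3,5,7-trioxooctanoate A6 cyclises under Mg(OMe)2 by Claisen condensation of its C6 methylene onto the ester carbon C1. Enolisation gives 2-(4-methoxyphenyl)-1-(2,4,6-trihydroxyphenyl)ethanone A5, the same substance as 9.
- Merits: no protecting groups, a biomimetic ring construction, and arrival at the compound the chosen route reaches only after step 5.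
- Weak points: A6 must be built by polyanion chemistry and is prone to aldol closure (C2 onto C7, giving a resorcylate) and to pyranone formation. The mode of cyclisation depends delicately on the counter-ion, and the benzylic CH2 is a further acidic site.
- Comparison: if A6 were available in two or three reliable steps, this road would equal or beat the five steps to 9. The chosen plan sets against it that each of its steps is predictable. Everything after A5 would be identical to steps 6 to 10, so nothing is gained in the regiochemical part.

**Alternative 3:** The cut removes the C6–C(=O) bond and the neighbouring C–O bond together. CsF releases 3-(methoxymethoxy)-5-[(2-methylbut-3-yn-2-yl)oxy]benzyne A9 from silyl triflate A8. The carboxylate of 4-methoxyphenylacetic acid A10 adds to the carbon of aryne A9 remote from the MOM ether, and the aryl anion takes the acyl group by intramolecular transfer. The product is 1-{2-hydroxy-6-(methoxymethoxy)-4-[(2-methylbut-3-yn-2-yl)oxy]phenyl}-2-(4-methoxyphenyl)ethanone A7, the same substance as 12.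
- Merits: the most convergent of the four. The three oxygens are already differentiated in A7, so steps 5 to 7 of the chosen route fall away and only rearrangement, methylation and deprotection remain.
- Weak points: the burden moves to A8, a phloroglucinol with three different oxygen substituents and an ortho silyl group, again reachable only through statistical protections. Protonation of the aryl anion by free acid A10 (simple O-arylation without acyl transfer) competes. The terminal alkyne and the acidic benzylic CH2 are exposed to fluoride and aryne.
- Comparison: this road is clearly shorter after its key step. The chosen plan sets against it starting materials that need no statistical step and a catalytic key reaction of a well-established type, and pays for this with three extra functional-group steps.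

Key step: step 4

Remark: 6 is taken to be a titrated THF solution of the benzylzinc chloride–LiCl complex, written without its LiCl; 7 is used as the gas at atmospheric pressure.

## Route

Step 1
Reactants: 1 phloroglucinol (benzene-1,3,5-triol)
Product: 2 1,3,5-tris(methoxymethoxy)benzene
Conditions: NaH, MOMCl, DMF, 0 °C to rt
Reagents that add atoms: chloromethyl methyl ether (MOMCl), COCCl
Why: Williamson-type O-alkylation of the tris-phenoxide; the hard alkoxymethyl chloride in a dipolar aprotic solvent reacts at oxygen, not carbon, and gives the threefold-symmetric triether.

Step 2
Reactants: 2 1,3,5-tris(methoxymethoxy)benzene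
Product: 4 2-iodo-1,3,5-tris(methoxymethoxy)benzene, via [2,4,6-tris(methoxymethoxy)phenyl]lithium 3 (not isolated)
Conditions: n-BuLi, THF, 0 °C; then I2, THF, −78 °C to rt
Reagents that add atoms: iodine, II
Why: Directed ortho-metalation; every ring hydrogen lies between two coordinating MOM ethers and all three are equivalent, so one aryllithium forms and iodinolysis gives a single mono-iodide.

Step 3
Reactants: 5 4-methoxybenzyl chloride
Product: 6 (4-methoxybenzyl)zinc chloride (THF solution)
Conditions: Zn dust (activated with BrCH2CH2Br and Me3SiCl), LiCl, THF, 25 °C
Reagents that add atoms: zinc, [Zn]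
Why: Direct insertion of zinc metal into the benzylic C–Cl bond; LiCl takes the organozinc off the metal surface so that insertion runs at room temperature, where Wurtz-type homocoupling of the electron-rich benzyl halide is slow.

Step 4
Reactants: 4 2-iodo-1,3,5-tris(methoxymethoxy)benzene; 6 (4-methoxybenzyl)zinc chloride; 7 carbon monoxide
Product: 8 2-(4-methoxyphenyl)-1-[2,4,6-tris(methoxymethoxy)phenyl]ethanone
Conditions: Pd(PPh3)4 (5 mol %), CO (1 atm), THF, 50 °C, slow addition of 6
Reagents that add atoms: none
Why: Carbonylative Negishi coupling, a known palladium-catalysed three-component reaction of aryl iodides, CO and organozinc halides. Zerovalent palladium inserts into the C–I bond of 4, CO inserts into the aryl–palladium bond to give an aroyl complex of divalent palladium, 6 transfers its benzyl group to that complex, and reductive elimination forms the C(=O)–CH2 bond and returns zerovalent palladium. Both bonds of the ketone carbon, C6–C(=O) and C(=O)–CH2, are thus made in one catalytic cycle; no ring is closed and no stereocentre is formed. The selectivity needed is carbonylative over direct aryl–benzyl coupling: the two ortho MOM ethers crowd the arylpalladium centre, which slows transmetalation there and favours migratory insertion of the small CO ligand, since insertion moves the metal one atom away from the crowding. The CO atmosphere and slow addition of 6 keep the zinc reagent scarce until the aroyl complex has formed. No regiochemical question arises because 4 is symmetric, and the MOM acetals, the aryl methyl ether and the product ketone are inert to a benzylzinc halide.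

Step 5
Reactants: 8 2-(4-methoxyphenyl)-1-[2,4,6-tris(methoxymethoxy)phenyl]ethanone
Product: 9 2-(4-methoxyphenyl)-1-(2,4,6-trihydroxyphenyl)ethanone
Conditions: HCl (3 M aq), MeOH, 55 °C
Reagents that add atoms: none
Why: Acid-catalysed acetal exchange with methanol removes all three MOM groups; the aryl methyl ether and the aryl ketone are stable to dilute protic acid.

Step 6
Reactants: 9 2-(4-methoxyphenyl)-1-(2,4,6-trihydroxyphenyl)ethanone; 10 3-chloro-3-methylbut-1-yne
Product: 11 1-{2,6-dihydroxy-4-[(2-methylbut-3-yn-2-yl)oxy]phenyl}-2-(4-methoxyphenyl)ethanone
Conditions: K2CO3 (1.1 equiv), KI, CuI (cat.), acetone, 50 °C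
Reagents that add atoms: none
Why: CuI-assisted propargylic etherification; the hydroxyl para to the ketone is the most acidic (a vinylogous carboxylic acid) and is not tied up in the chelate, so one equivalent of carbonate ionises it alone, and the tertiary electrophile is slow to react at the crowded ortho hydroxyls.

Step 7
Reactants: 11 1-{2,6-dihydroxy-4-[(2-methylbut-3-yn-2-yl)oxy]phenyl}-2-(4-methoxyphenyl)ethanone
Product: 12 1-{2-hydroxy-6-(methoxymethoxy)-4-[(2-methylbut-3-yn-2-yl)oxy]phenyl}-2-(4-methoxyphenyl)ethanone
Conditions: MOMCl (1.1 equiv), i-Pr2NEt, CH2Cl2, 0 °C
Reagents that add atoms: chloromethyl methyl ether (MOMCl), COCCl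
Why: Mono-protection of a symmetric 2,6-dihydroxyaryl ketone; the two hydroxyls are equivalent, and once one is masked the other is locked in the hydrogen bond to the ketone and reacts far more slowly, as in the standard partial MOM protection of ortho-hydroxyaryl ketones.

Step 8
Reactants: 12 1-{2-hydroxy-6-(methoxymethoxy)-4-[(2-methylbut-3-yn-2-yl)oxy]phenyl}-2-(4-methoxyphenyl)ethanone
Product: 15 1-[5-hydroxy-7-(methoxymethoxy)-2,2-dimethyl-2H-chromen-6-yl]-2-(4-methoxyphenyl)ethanone, via allenylphenol 13 (not isolated), via ortho-quinone methide 14 (not isolated)
Conditions: PhNEt2, 150 °C
Reagents that add atoms: none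
Why: Aromatic propargyl Claisen rearrangement followed by enolisation to 13, a 1,5-hydrogen shift to 14 and oxa-6π electrocyclisation, the standard route from aryl 1,1-dimethylpropargyl ethers to 2,2-dimethylchromenes. The chelate between the free hydroxyl and the ketone fixes the ring double bonds as in resacetophenone ethers, so the sigmatropic shift should go to the carbon next to the chelated hydroxyl, and the hydrogen bond survives in the dienone formed.

Step 9
Reactants: 15 1-[5-hydroxy-7-(methoxymethoxy)-2,2-dimethyl-2H-chromen-6-yl]-2-(4-methoxyphenyl)ethanone
Product: 16 1-[5-methoxy-7-(methoxymethoxy)-2,2-dimethyl-2H-chromen-6-yl]-2-(4-methoxyphenyl)ethanone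
Conditions: MeI (excess), K2CO3, acetone, reflux
Reagents that add atoms: iodomethane, CI
Why: Williamson O-methylation of the chelated phenol; carbonate is strong enough for the phenol but too weak to enolise the benzylic ketone appreciably in acetone, so O-methylation should prevail over C-methylation.

Step 10
Reactants: 16 1-[5-methoxy-7-(methoxymethoxy)-2,2-dimethyl-2H-chromen-6-yl]-2-(4-methoxyphenyl)ethanone
Product: 17 1-(7-hydroxy-5-methoxy-2,2-dimethyl-2H-chromen-6-yl)-2-(4-methoxyphenyl)ethanone
Conditions: HCl (2 M aq), MeOH, 40 °C
Reagents that add atoms: none
Why: Acetal exchange; a MOM ether ortho to a ketone is unusually labile because the carbonyl oxygen assists departure, so conditions mild enough to leave the chromene double bond and both methyl ethers intact should be sufficient.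

## Compound list

1 | phloroglucinol (benzene-1,3,5-triol) | Oc1cc(O)cc(O)c1 | starting material
2 | 1,3,5-tris(methoxymethoxy)benzene | COCOc1cc(OCOC)cc(OCOC)c1 | intermediate
3 | [2,4,6-tris(methoxymethoxy)phenyl]lithium | [Li]c1c(OCOC)cc(OCOC)cc1OCOC | intermediate
4 | 2-iodo-1,3,5-tris(methoxymethoxy)benzene | COCOc1cc(OCOC)c(I)c(OCOC)c1 | intermediate
5 | 4-methoxybenzyl chloride | COc1ccc(CCl)cc1 | starting material
6 | (4-methoxybenzyl)zinc chloride | COc1ccc(C[Zn]Cl)cc1 | intermediate
7 | carbon monoxide | [C-]#[O+] | starting material
8 | 2-(4-methoxyphenyl)-1-[2,4,6-tris(methoxymethoxy)phenyl]ethanone | COCOc1cc(OCOC)c(C(=O)Cc2ccc(OC)cc2)c(OCOC)c1 | intermediate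
9 | 2-(4-methoxyphenyl)-1-(2,4,6-trihydroxyphenyl)ethanone | COc1ccc(CC(=O)c2c(O)cc(O)cc2O)cc1 | intermediate
10 | 3-chloro-3-methylbut-1-yne | CC(C)(Cl)C#C | starting material
11 | 1-{2,6-dihydroxy-4-[(2-methylbut-3-yn-2-yl)oxy]phenyl}-2-(4-methoxyphenyl)ethanone | COc1ccc(CC(=O)c2c(O)cc(OC(C)(C)C#C)cc2O)cc1 | intermediate
12 | 1-{2-hydroxy-6-(methoxymethoxy)-4-[(2-methylbut-3-yn-2-yl)oxy]phenyl}-2-(4-methoxyphenyl)ethanone | COCOc1cc(OC(C)(C)C#C)cc(O)c1C(=O)Cc1ccc(OC)cc1 | intermediate
13 | 1-[2,4-dihydroxy-6-(methoxymethoxy)-3-(3-methylbuta-1,2-dien-1-yl)phenyl]-2-(4-methoxyphenyl)ethanone | COCOc1cc(O)c(C=C=C(C)C)c(O)c1C(=O)Cc1ccc(OC)cc1 | intermediate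
14 | (6Z)-5-hydroxy-3-(methoxymethoxy)-4-[2-(4-methoxyphenyl)acetyl]-6-(3-methylbut-2-en-1-ylidene)cyclohexa-2,4-dien-1-one | COCOC1=CC(=O)/C(=C\C=C(C)C)C(O)=C1C(=O)Cc1ccc(OC)cc1 | intermediate
15 | 1-[5-hydroxy-7-(methoxymethoxy)-2,2-dimethyl-2H-chromen-6-yl]-2-(4-methoxyphenyl)ethanone | COCOc1cc2OC(C)(C)C=Cc2c(O)c1C(=O)Cc1ccc(OC)cc1 | intermediate
16 | 1-[5-methoxy-7-(methoxymethoxy)-2,2-dimethyl-2H-chromen-6-yl]-2-(4-methoxyphenyl)ethanone | COCOc1cc2OC(C)(C)C=Cc2c(OC)c1C(=O)Cc1ccc(OC)cc1 | intermediate
17 | 1-(7-hydroxy-5-methoxy-2,2-dimethyl-2H-chromen-6-yl)-2-(4-methoxyphenyl)ethanone | COc1ccc(CC(=O)c2c(O)cc3c(c2OC)C=CC(C)(C)O3)cc1 | target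

## Step count and risks

Total: 10 steps. Longest linear sequence: 9 steps (steps 1, 2, 4, 5, 6, 7, 8, 9, 10 from 1); step 3 is a one-step branch.

**Step 4 (key step).** The most likely failure is transfer of the benzyl group to the arylpalladium species before CO has inserted (direct aryl–benzyl coupling). Homocoupling of the benzylzinc reagent and slow oxidative addition of the very electron-rich iodide are further risks. The fallback gives up the CO construction and sets out from 1. Hoesch acylation of 1 with 4-methoxyphenylacetonitrile (HCl gas, ZnCl2, Et2O, 0 °C) gives the ketiminium salt 2-(4-methoxyphenyl)-1-(2,4,6-trihydroxyphenyl)ethan-1-iminium chloride F1. Hydrolysis in hot water then gives the ketone and returns to the route at 9. This classical path is shorter than steps 1 to 5 and is the reason the key step carries little strategic risk for the route as a whole.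

**Step 6.** With three free phenols, alkylation may continue at an ortho hydroxyl or go to ring carbon, and the tertiary chloride may react sluggishly. The fallback sets out from 9 and changes the ring construction. Condensation with 3-methylbut-2-enal A4 under ethylenediammonium diacetate catalysis (Knoevenagel condensation and oxa-6π closure) would give 1-(5,7-dihydroxy-2,2-dimethyl-2H-chromen-6-yl)-2-(4-methoxyphenyl)ethanone F2. Closure onto an ortho oxygen would give an isomer that would have to be separated. MOM protection of the less hindered C7 hydroxyl of F2 (MOMCl, i-Pr2NEt, CH2Cl2) returns to the route at 15.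

**Step 8.** The sigmatropic shift may go to the carbon next to the MOM ether instead of the chelated hydroxyl, because both ortho carbons are flanked by oxygen; thermal loss of the acetal is a lesser risk. The fallback uses the same bias the other way round and sets out from 11. Mono-methylation (MeI, 1 equiv, K2CO3, acetone) gives 1-{2-hydroxy-6-methoxy-4-[(2-methylbut-3-yn-2-yl)oxy]phenyl}-2-(4-methoxyphenyl)ethanone F3. Its thermal rearrangement next to the methoxy-bearing carbon would lead directly to 17, and steps 7, 9 and 10 would fall away.

**Step 9.** Methylation of the hindered, hydrogen-bonded hydroxyl may be slow enough for C-methylation at the benzylic CH2 to compete. The fallback sets out from 15 and avoids base altogether: Mitsunobu etherification with methanol (PPh3, diisopropyl azodicarboxylate, THF) activates the alcohol instead of the phenoxide and returns to the route at 16. This detour makes no new compound and is entered as F0.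

## Further compounds

F1 | step 4 | 2-(4-methoxyphenyl)-1-(2,4,6-trihydroxyphenyl)ethan-1-iminium chloride | COc1ccc(CC(=[NH2+])c2c(O)cc(O)cc2O)cc1.[Cl-]
F2 | step 6 | 1-(5,7-dihydroxy-2,2-dimethyl-2H-chromen-6-yl)-2-(4-methoxyphenyl)ethanone | COc1ccc(CC(=O)c2c(O)cc3OC(C)(C)C=Cc3c2O)cc1
F3 | step 8 | 1-{2-hydroxy-6-methoxy-4-[(2-methylbut-3-yn-2-yl)oxy]phenyl}-2-(4-methoxyphenyl)ethanone | COc1ccc(CC(=O)c2c(O)cc(OC(C)(C)C#C)cc2OC)cc1
F0 | step 9 | none | none
A1 | alternative 1 | 5-methoxy-7-(methoxymethoxy)-2,2-dimethyl-2H-chromene | COCOc1cc(OC)c2C=CC(C)(C)Oc2c1
A2 | alternative 1 | 3-methoxy-5-(methoxymethoxy)-2-(trimethylsilyl)phenyl trifluoromethanesulfonate | COCOc1cc(OC)c([Si](C)(C)C)c(OS(=O)(=O)C(F)(F)F)c1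
A3 | alternative 1 | 3-methoxy-5-(methoxymethoxy)benzyne | COCOC1=CC#CC(OC)=C1
A4 | alternative 1 | 3-methylbut-2-enal | CC(C)=CC=O
A5 | alternative 2 | 2-(4-methoxyphenyl)-1-(2,4,6-trihydroxyphenyl)ethanone | COc1ccc(CC(=O)c2c(O)cc(O)cc2O)cc1
A6 | alternative 2 | methyl 8-(4-methoxyphenyl)-3,5,7-trioxooctanoate | COC(=O)CC(=O)CC(=O)CC(=O)Cc1ccc(OC)cc1
A7 | alternative 3 | 1-{2-hydroxy-6-(methoxymethoxy)-4-[(2-methylbut-3-yn-2-yl)oxy]phenyl}-2-(4-methoxyphenyl)ethanone | COCOc1cc(OC(C)(C)C#C)cc(O)c1C(=O)Cc1ccc(OC)cc1
A8 | alternative 3 | 3-(methoxymethoxy)-5-[(2-methylbut-3-yn-2-yl)oxy]-2-(trimethylsilyl)phenyl trifluoromethanesulfonate | COCOc1cc(OC(C)(C)C#C)cc(OS(=O)(=O)C(F)(F)F)c1[Si](C)(C)C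
A9 | alternative 3 | 3-(methoxymethoxy)-5-[(2-methylbut-3-yn-2-yl)oxy]benzyne | COCOC1=CC(OC(C)(C)C#C)=CC#C1
A10 | alternative 3 | 4-methoxyphenylacetic acid | COc1ccc(CC(=O)O)cc1
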